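**Convention and assumption.** Flavan numbering (O1, C2, C3, C4, C4a, C5–C8, C8a) is used for both halves; unit A is the 5‑hydroxy‑6,7‑dimethoxy half and unit B the 5,6,7‑trimethoxy half. Compounds 1, 5 and 11 are taken as commercial. Diol 10 is drawn as the 2,4‑cis epimer that the chelate model predicts; either C4 epimer serves, because C4 of unit A becomes planar in step 14.

## The problem

Beilschmieflavonoid B (21) is two flavan units joined only by an ether oxygen between their C4 atoms. Unit B is simply the 5‑O‑methyl ether of unit A, so the halves differ by one methyl group and must be differentiated from the start. All four stereocentres are (2S,4R): each pyran ring carries an equatorial phenyl at C2 and an axial, 2,4‑trans oxygen at C4. The C2 centres have to come from a chiral carbinol. They can then control C4, because a nucleophile adding to a planar C4 of the half‑chair enters axially, trans to phenyl. Both C4–O bonds are 2,4,6‑trioxygenated benzylic ether bonds that ionise in mild acid, which would scramble the halves, epimerise C4 or give flav‑3‑enes. β‑Aryloxy carbonyl intermediates can also lose C2 by expelling the aryloxide under base. Ring closure of unit B is unambiguous, since its trimethoxyphenoxy ring has two equivalent ortho carbons. In unit A the two free ring carbons (future C4a and C8) are both flanked by oxygen, and an ordinary electrophilic closure cannot choose between them. The enabling feature is the free O5–H of unit A, ortho to C4a and peri to C4: a metal on O5 can deliver a C4 aldehyde to C4a only, and the resulting 4‑OH/5‑OH pair is a latent ortho‑quinone methide that makes C4 electrophilic without acid.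

## Retrosynthesis

**C4(A)–O bond.** Target 21 is cut at the bond between C4 of unit A and the bridging oxygen, giving diol 10 and the trans alcohol 19 by way of quinone methide 20. The neighbouring cut at C4(B)–O would need a cation of unit B, which only acid can produce, and acid ionises both halves. Unit A can be activated under neutral conditions because of O5–H, and 19 then keeps its C4–O bond and configuration. The precursors are two monomeric flavan‑4‑ols, and the C4 configuration of 10 no longer matters. The forward step must add 19 from the axial face faster than 10 condenses with itself.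

**C4 of unit B.** Alcohol 19 is traced to its cis epimer 17 through ester 18, because hydride reduction of flavanone 16 delivers the cis alcohol and the trans one needs an inversion. Methylating 10 would also give 17, but that would hang both halves on the one unproven step and on its provisional C4 configuration, so unit B gets its own branch.

**C4–C4a of unit B.** Flavanone 16 is cut at C4–C4a to acid 14. An intramolecular Friedel–Crafts acylation is acceptable here, and only here, because both ortho carbons of the phenoxy ring are equivalent. Acid 14 comes from aldehyde 13 and alkene 12. The acylation must not ionise the benzylic C2–O bond.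

**O1–C2 of unit B.** Alkene 12 is cut at O1–C2 into phenol 11 and (R)‑alcohol 5. A Mitsunobu reaction with inversion sets C2, and the terminal alkene is a masked C4 carbonyl that does not suffer β‑elimination during the etherification.

**C4–C4a of unit A (key cut).** Diol 10 is cut at C4–C4a to the phenol aldehyde 8, passing through the magnesium phenoxide 9. Acylation as in unit B, or an acid‑mediated hydroxyalkylation, would give mixtures of the 5‑hydroxy and 7‑hydroxy series. The conservative neighbour is peri‑selective demethylation of 16 followed by reduction. It is shorter on paper (two steps from 16) and is held as the reserve, because it exposes a flavanone whose ring can open to the chalcone to a strong Lewis acid. The chosen cut reaches the diol oxidation level directly from an acyclic precursor with one stereocentre. It asks for bond formation ortho to O5 that outruns loss of the aryloxide.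

**O1–C2 of unit A.** Aldehyde 8 comes from silyl ether 7, alkene 6, and then phenol 4 plus alcohol 5 by the same Mitsunobu cut. O5 stays silylated through the oxidative steps, because a free ortho‑methoxyphenol would not survive periodate.

**Differentiating the two phenolic oxygens.** Phenol 4 comes from aldehyde 2 through formate 3, and 2 from benzaldehyde 1. The Baeyer–Villiger reaction turns the aldehyde carbon into O1, so the oxygen next to a methoxyl (future O5) is the one that is protected, without any selective alkylation of a resorcinol.

## Roads not taken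

**Alternative 1:** Cut O1–C8a and C4–C4a of unit B at once. CsF would release 3,4,5‑trimethoxybenzyne A3 from silyl triflate A2. The alkoxide of methyl (S)‑3‑hydroxy‑3‑phenylpropanoate A4 adds to the aryne carbon remote from the flanking methoxyl, and the aryl anion acylates on the ester to give flavanone A1, the same compound as 16.
- Merits: one convergent operation replaces steps 7–10, the regiochemistry follows from aryne polarisation, and no acid is used.
- Weak points: A2 needs several steps from 11 (bromination, silylation, silyl migration, triflation). The basic fluoride medium invites retro‑aldol cleavage or dehydration of A4 and ring opening of A1 to the chalcone, which erases C2. It also builds only the half that has no regiochemical problem; unit A would need its own aryne with a protected O5, then deprotection and reduction.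
- Comparison: for the flavanone of unit B this road is probably as short or shorter, and that is conceded. The chosen plan sets against it that its central step solves the unsymmetrical half and uses the free phenol twice, first to direct the C–C bond and then to unlock the ether bond.

**Alternative 2:** Cut both C4–C4a bonds and one C4–O bond together. Two molecules of aldehyde A5 (the same compound as 13) would react under Me3SiOTf: one cyclises to a 4‑silyloxyflavan, condenses with the second to an oxocarbenium ion, and this cyclises to bis ether A6.
- Merits: three steps from 11 and 5 to the whole dimeric skeleton, with both C4 centres set by axial attack in one event.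
- Weak points: A6 is the C2‑symmetric bis(trimethoxy) compound, one methyl group too many. Removing exactly one of two equivalent 5‑methoxy groups has no carbonyl to direct it, and the Lewis acids that cleave aryl methyl ethers would first ionise the doubly benzylic ether. A crossed dimerisation with an O5‑protected unit A aldehyde would be statistical and would reopen the C4a/C8 question.
- Comparison: far better step economy to the dimer. The chosen plan is longer but differentiates the halves from the first step and never has to desymmetrise.

**Alternative 3:** Cut C4–C4a of unit B last. Acid A11 (the same compound as 14) would be esterified with the 5‑O‑allyl trans flavan‑4‑ol A10 of unit A to give ester A9. Reduction and in‑situ acetylation give α‑acetoxy ether A8. BF3·OEt2 at low temperature ionises A8 to an oxocarbenium ion at the future C4 of unit B, which the trimethoxyphenoxy ring attacks to give A7. Deallylation with zerovalent palladium would finish.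
- Merits: the bridging oxygen comes from a defined alcohol and is never exchanged, no partner is needed in excess, and the cyclisation is on the symmetrical ring.
- Weak points: A10 still requires a regiocontrolled closure of unit A, plus protection and inversion. The acetal A8 has two leaving groups, and loss of the unit A flavanyloxy group as a trioxygenated benzylic cation competes with loss of acetate. The C4 configuration of unit B rests on a conformational preference in the cyclisation. The endgame takes four steps against one.
- Comparison: it is the more controlled way to make the ether bond, and that is a real advantage over an equilibrium addition. The chosen plan sets against it brevity and the absence of any Lewis acid once the bis‑benzylic ether exists.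

Key step: step 6

## Route

Step 1
Reactants: 1 3-hydroxy-4,5-dimethoxybenzaldehyde
Product: 2 3,4-dimethoxy-5-(triisopropylsilyloxy)benzaldehyde
Conditions: i-Pr3SiCl, imidazole, DMF, rt
Reagents that add atoms: triisopropylsilyl chloride, CC(C)[Si](Cl)(C(C)C)C(C)C
Why: Imidazole-promoted silylation of a phenol; the bulky silyl ether is chosen to survive peracid, brief methanolysis, Mitsunobu and osmium/periodate conditions and still leave with buffered fluoride.

Step 2
Reactants: 2 3,4-dimethoxy-5-(triisopropylsilyloxy)benzaldehyde
Product: 4 3,4-dimethoxy-5-(triisopropylsilyloxy)phenol, via aryl formate 3 (not isolated)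
Conditions: mCPBA, CH2Cl2, 0 °C to rt; then K2CO3 (cat.), MeOH, 0 °C
Reagents that add atoms: meta-chloroperbenzoic acid, OOC(=O)c1cccc(Cl)c1
Why: Baeyer–Villiger oxidation in which the electron-rich aryl group (para-methoxy) migrates in preference to hydride; the formate is cleaved by mild methanolysis, leaving the future O1 as the only free hydroxyl.

Step 3
Reactants: 4 3,4-dimethoxy-5-(triisopropylsilyloxy)phenol; 5 (R)-1-phenylbut-3-en-1-ol
Product: 6 1,2-dimethoxy-5-[(S)-1-phenylbut-3-enyloxy]-3-(triisopropylsilyloxy)benzene
Conditions: PPh3, DIAD, PhMe, 0 °C to rt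
Reagents that add atoms: none
Why: Mitsunobu etherification of a secondary benzylic alcohol by an unhindered phenol with inversion, (R)-carbinol to (S)-ether; this sets C2 of unit A.

Step 4
Reactants: 6 1,2-dimethoxy-5-[(S)-1-phenylbut-3-enyloxy]-3-(triisopropylsilyloxy)benzene
Product: 7 (S)-3-[3,4-dimethoxy-5-(triisopropylsilyloxy)phenoxy]-3-phenylpropanal
Conditions: OsO4 (cat.), NaIO4, 2,6-lutidine, dioxane–H2O, rt
Reagents that add atoms: osmium tetroxide, O=[Os](=O)(=O)=O (catalytic carrier of the carbonyl oxygen); sodium periodate, [Na+].[O-]I(=O)(=O)=O (replenishes it)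
Why: Lemieux–Johnson cleavage of the terminal alkene; 2,6-lutidine keeps the medium near neutral so the β-aryloxy aldehyde should not eliminate, and the silyl ether keeps the ortho-methoxyphenol away from periodate.

Step 5
Reactants: 7 (S)-3-[3,4-dimethoxy-5-(triisopropylsilyloxy)phenoxy]-3-phenylpropanal
Product: 8 (S)-3-(3-hydroxy-4,5-dimethoxyphenoxy)-3-phenylpropanal
Conditions: Bu4NF, AcOH (1:1), THF, 0 °C
Reagents that add atoms: none
Why: Fluoride cleavage of an aryl silyl ether, buffered with acetic acid so that neither a free phenoxide nor an aldehyde enolate can expel the aryloxy group; 8 is to be used at once.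

Step 6
Reactants: 8 (S)-3-(3-hydroxy-4,5-dimethoxyphenoxy)-3-phenylpropanal
Product: 10 (2S,4S)-5-hydroxy-6,7-dimethoxyflavan-4-ol, via chloromagnesium phenoxide 9 (not isolated)
Conditions: MgCl2, Et3N, MeCN, 0 °C to rt, slow addition of 8 (0.02 M); pH 7 buffer
Reagents that add atoms: none
Why: Proposed new method: triethylamine and MgCl2 convert the phenol into chloromagnesium phenoxide 9, whose magnesium also binds the tethered aldehyde oxygen, so that the ortho carbon C4a adds to the activated carbonyl through a closed six-membered array (O5–Mg–O=C4···C4a–C5) and the dienone formed rearomatises to the magnesium chelate of the 4,5-diol; the closest known reaction type is the intermolecular ortho-specific hydroxyalkylation of magnesium phenoxides by aldehydes (the basis of the MgCl2/Et3N ortho-formylation with paraformaldehyde), here carried out within one molecule. The pyran ring of unit A closes in the 6-exo-trig mode, forming C4–C4a while the O1–C2–C3 chain adopts a chair-like arrangement. The new stereocentre C4 is controlled by C2 and by the chelate: phenyl sits equatorial and the carbonyl oxygen must point towards O5, that is pseudoequatorial, which predicts the 2,4-cis (4S) diol; the assignment is provisional and does not matter later, because C4 is planar in step 14. The selectivity needed is C4a over C8: the other carbon ortho to O5 (C6) carries a methoxyl, and C8, para to O5, cannot be reached by an aldehyde held on the O5-bound magnesium. Loss of the aryloxy group by E1cB is disfavoured because the leaving group would be a phenoxide already carrying the O5 negative charge. High dilution and low temperature should limit intermolecular aldol and hydride-transfer (Meerwein–Ponndorf–Verley) side reactions, and the neutral work-up protects the acid-labile diol.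

Step 7
Reactants: 11 3,4,5-trimethoxyphenol; 5 (R)-1-phenylbut-3-en-1-ol
Product: 12 1,2,3-trimethoxy-5-[(S)-1-phenylbut-3-enyloxy]benzene
Conditions: PPh3, DIAD, PhMe, 0 °C to rt
Reagents that add atoms: none
Why: The same Mitsunobu etherification with inversion; it sets C2 of unit B as (S).

Step 8
Reactants: 12 1,2,3-trimethoxy-5-[(S)-1-phenylbut-3-enyloxy]benzene
Product: 13 (S)-3-phenyl-3-(3,4,5-trimethoxyphenoxy)propanal
Conditions: OsO4 (cat.), NaIO4, 2,6-lutidine, dioxane–H2O, rt
Reagents that add atoms: osmium tetroxide, O=[Os](=O)(=O)=O (catalytic carrier of the carbonyl oxygen); sodium periodate, [Na+].[O-]I(=O)(=O)=O (replenishes it)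
Why: Lemieux–Johnson cleavage as in step 4; trialkoxyaryl ethers are not attacked by periodate.

Step 9
Reactants: 13 (S)-3-phenyl-3-(3,4,5-trimethoxyphenoxy)propanal
Product: 14 (S)-3-phenyl-3-(3,4,5-trimethoxyphenoxy)propanoic acid
Conditions: NaClO2, NaH2PO4, 2-methylbut-2-ene, t-BuOH–H2O, 0 °C to rt
Reagents that add atoms: sodium chlorite, [Na+].[O-]Cl=O
Why: Pinnick oxidation; the alkene scavenger removes hypochlorous acid before it can chlorinate the electron-rich ring, and the stereocentre is not involved.

Step 10
Reactants: 14 (S)-3-phenyl-3-(3,4,5-trimethoxyphenoxy)propanoic acid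
Product: 16 (S)-5,6,7-trimethoxyflavanone, via mixed trifluoroacetic anhydride 15 (not isolated)
Conditions: (CF3CO)2O, CH2Cl2, 0 °C to rt
Reagents that add atoms: none
Why: Intramolecular Friedel–Crafts acylation through the mixed anhydride; the two ortho carbons of the trimethoxyphenoxy ring are equivalent, so only one flavanone can form, and the absence of a strong Lewis acid should leave the benzylic C2–O bond intact.

Step 11
Reactants: 16 (S)-5,6,7-trimethoxyflavanone
Product: 17 (2S,4S)-5,6,7-trimethoxyflavan-4-ol
Conditions: NaBH4, MeOH–THF, 0 °C
Reagents that add atoms: none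
Why: Hydride reduction of a flavanone; axial attack on the half-chair with equatorial phenyl should give the equatorial, 2,4-cis alcohol, and the short cold reaction avoids ring opening to the chalcone.

Step 12
Reactants: 17 (2S,4S)-5,6,7-trimethoxyflavan-4-ol
Product: 18 (2S,4R)-5,6,7-trimethoxyflavan-4-yl 4-nitrobenzoate
Conditions: 4-O2NC6H4CO2H, PPh3, DIAD, THF, 0 °C to rt
Reagents that add atoms: 4-nitrobenzoic acid, OC(=O)c1ccc(cc1)[N+](=O)[O-]
Why: Mitsunobu inversion at C4; direct displacement and capture of an ion pair from the axial face both lead to the trans (4R) ester.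

Step 13
Reactants: 18 (2S,4R)-5,6,7-trimethoxyflavan-4-yl 4-nitrobenzoate
Product: 19 (2S,4R)-5,6,7-trimethoxyflavan-4-ol
Conditions: LiOH, THF–H2O, 0 °C to rt; neutral work-up
Reagents that add atoms: none
Why: Saponification by acyl–oxygen cleavage retains C4; water is the only nucleophile present, so any ionisation would also return the axial alcohol.

Step 14
Reactants: 10 (2S,4S)-5-hydroxy-6,7-dimethoxyflavan-4-ol; 19 (2S,4R)-5,6,7-trimethoxyflavan-4-ol
Product: 21 beilschmieflavonoid B, via ortho-quinone methide 20 (not isolated)
Conditions: 19 (2 equiv), 4 Å molecular sieves, PhMe, 70 °C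
Reagents that add atoms: none
Why: Thermal loss of water from the hydrogen-bonded 4,5-diol gives quinone methide 20 under neutral conditions, and conjugate addition of an alcohol to such a species is a known way to make ortho-hydroxybenzyl ethers; 19 cannot ionise without acid and keeps its C4 configuration. The alcohol should add to C4 of the half-chair along the axial direction with phenyl equatorial, giving 4R in unit A, which is also the epimer expected to be favoured at equilibrium because an axial C4 substituent avoids the peri oxygen; the sieves take up water and excess 19 is recoverable.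

## Compound list

1 | 3-hydroxy-4,5-dimethoxybenzaldehyde | COc1cc(C=O)cc(O)c1OC | starting material
2 | 3,4-dimethoxy-5-(triisopropylsilyloxy)benzaldehyde | COc1cc(C=O)cc(O[Si](C(C)C)(C(C)C)C(C)C)c1OC | intermediate
3 | 3,4-dimethoxy-5-(triisopropylsilyloxy)phenyl formate | COc1cc(OC=O)cc(O[Si](C(C)C)(C(C)C)C(C)C)c1OC | intermediate (not isolated)
4 | 3,4-dimethoxy-5-(triisopropylsilyloxy)phenol | COc1cc(O)cc(O[Si](C(C)C)(C(C)C)C(C)C)c1OC | intermediate
5 | (R)-1-phenylbut-3-en-1-ol | O[C@H](CC=C)c1ccccc1 | starting material
6 | 1,2-dimethoxy-5-[(S)-1-phenylbut-3-enyloxy]-3-(triisopropylsilyloxy)benzene | C=CC[C@@H](c1ccccc1)Oc1cc(O[Si](C(C)C)(C(C)C)C(C)C)c(OC)c(OC)c1 | intermediate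
7 | (S)-3-[3,4-dimethoxy-5-(triisopropylsilyloxy)phenoxy]-3-phenylpropanal | O=CC[C@@H](c1ccccc1)Oc1cc(O[Si](C(C)C)(C(C)C)C(C)C)c(OC)c(OC)c1 | intermediate
8 | (S)-3-(3-hydroxy-4,5-dimethoxyphenoxy)-3-phenylpropanal | O=CC[C@@H](c1ccccc1)Oc1cc(O)c(OC)c(OC)c1 | intermediate
9 | chloromagnesium 2,3-dimethoxy-5-[(S)-3-oxo-1-phenylpropoxy]phenoxide | O=CC[C@@H](c1ccccc1)Oc1cc(O[Mg]Cl)c(OC)c(OC)c1 | intermediate (not isolated)
10 | (2S,4S)-5-hydroxy-6,7-dimethoxyflavan-4-ol (2,4-cis; C4 provisional) | COc1cc2c(c(O)c1OC)[C@@H](O)C[C@@H](c1ccccc1)O2 | intermediate
11 | 3,4,5-trimethoxyphenol | COc1cc(O)cc(OC)c1OC | starting material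
12 | 1,2,3-trimethoxy-5-[(S)-1-phenylbut-3-enyloxy]benzene | C=CC[C@@H](c1ccccc1)Oc1cc(OC)c(OC)c(OC)c1 | intermediate
13 | (S)-3-phenyl-3-(3,4,5-trimethoxyphenoxy)propanal | O=CC[C@@H](c1ccccc1)Oc1cc(OC)c(OC)c(OC)c1 | intermediate
14 | (S)-3-phenyl-3-(3,4,5-trimethoxyphenoxy)propanoic acid | OC(=O)C[C@@H](c1ccccc1)Oc1cc(OC)c(OC)c(OC)c1 | intermediate
15 | (S)-3-phenyl-3-(3,4,5-trimethoxyphenoxy)propanoic trifluoroacetic anhydride | O=C(C[C@@H](c1ccccc1)Oc1cc(OC)c(OC)c(OC)c1)OC(=O)C(F)(F)F | intermediate (not isolated)
16 | (S)-5,6,7-trimethoxyflavanone | COc1cc2c(c(OC)c1OC)C(=O)C[C@@H](c1ccccc1)O2 | intermediate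
17 | (2S,4S)-5,6,7-trimethoxyflavan-4-ol (2,4-cis) | COc1cc2c(c(OC)c1OC)[C@@H](O)C[C@@H](c1ccccc1)O2 | intermediate
18 | (2S,4R)-5,6,7-trimethoxyflavan-4-yl 4-nitrobenzoate | COc1cc2c(c(OC)c1OC)[C@H](OC(=O)c1ccc(cc1)[N+](=O)[O-])C[C@@H](c1ccccc1)O2 | intermediate
19 | (2S,4R)-5,6,7-trimethoxyflavan-4-ol (2,4-trans) | COc1cc2c(c(OC)c1OC)[C@H](O)C[C@@H](c1ccccc1)O2 | intermediate
20 | (S)-6,7-dimethoxy-2-phenyl-2,3-dihydrochromen-5-one (ortho-quinone methide of unit A, C4=C4a) | O=C1C(OC)=C(OC)C=C2O[C@H](c3ccccc3)CC=C12 | intermediate (not isolated)
21 | beilschmieflavonoid B, (2S,4R)-6,7-dimethoxy-2-phenyl-4-{[(2S,4R)-5,6,7-trimethoxy-2-phenylchroman-4-yl]oxy}chroman-5-ol | COc1cc2c(c(O)c1OC)[C@H](O[C@@H]1C[C@@H](c3ccccc3)Oc3cc(OC)c(OC)c(OC)c31)C[C@@H](c1ccccc1)O2 | target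

## Step count and risks

Total: 14 steps (1–6 for unit A, 7–13 for unit B, 14 the union). Longest linear sequence: 8 steps (7–14).

**Step 6 (key step).** The phenoxide may fail to close before other processes take over: elimination of the aryloxide from the magnesium-activated aldehyde, hydride transfer between the product alkoxide and unreacted aldehyde, early formation and oligomerisation of the quinone methide from the product chelate, or an open, non-chelated pathway that reaches C8.
Fallback by known chemistry, setting out from 16 and returning at 10: BCl3 (CH2Cl2, −78 to 0 °C) cleaves only the methoxyl peri to the carbonyl, the one that can chelate boron, to give (S)-5-hydroxy-6,7-dimethoxyflavanone F1. NaBH4 (MeOH–THF, 0 °C) then reduces F1 from the axial direction to the cis diol 10. The regiochemistry is inherited from the symmetry of 11; the Lewis acid step must be kept cold to avoid ring opening at C2.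

**Step 14.** The addition is reversible, so conversion may stall. Diol 10 may condense with itself through its own hydroxyls, 20 may dimerise or tautomerise to the flav-3-ene, the electron-rich C8 positions may be C-alkylated, and prolonged equilibration could erode the facial preference.
Fallback, setting out from 10 and returning at 21: Boc2O with i-Pr2NEt and catalytic DMAP gives the phenol carbonate tert-butyl (2S,4S)-4-hydroxy-6,7-dimethoxy-2-phenylchroman-5-yl carbonate F2. Separately, 19 is deprotonated with t-BuMgCl to chloromagnesium (2S,4R)-5,6,7-trimethoxyflavan-4-olate F3. Mixing the two in THF from −78 °C to rt triggers alkoxide exchange, oxygen-to-oxygen migration of the carbonate and loss of tert-butyl carbonate. This forms 20 irreversibly at low temperature, and F3 is the nucleophile at hand.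

**Step 3.** The activated benzylic oxyphosphonium may ionise, with partial loss of configuration, or eliminate to 1-phenylbuta-1,3-diene. Step 7 is the same reaction on a simpler phenol and would show the problem first.
Fallback, setting out from 4 and returning at 7: a Mitsunobu reaction with (R)-3-chloro-1-phenylpropan-1-ol F4, whose saturated chain cannot form a conjugated diene, gives (S)-[5-(3-chloro-1-phenylpropoxy)-2,3-dimethoxyphenoxy]triisopropylsilane F5. CsOAc with catalytic NaI in DMF gives (S)-3-[3,4-dimethoxy-5-(triisopropylsilyloxy)phenoxy]-3-phenylpropyl acetate F6. K2CO3 in MeOH at 0 °C gives (S)-3-[3,4-dimethoxy-5-(triisopropylsilyloxy)phenoxy]-3-phenylpropan-1-ol F7. Dess–Martin periodinane buffered with NaHCO3 then gives 7.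

**Step 10.** The mixed anhydride may expel the aryloxide to a cinnamoyl species that acylates and recloses without stereocontrol, and the ring may be trifluoroacetylated intermolecularly.
Fallback, setting out from 11 and returning at 16: C-acetylation with Ac2O and BF3·OEt2 gives 1-(2-hydroxy-4,5,6-trimethoxyphenyl)ethan-1-one F8. Me2NCH(OMe)2 gives (E)-3-(dimethylamino)-1-(2-hydroxy-4,5,6-trimethoxyphenyl)prop-2-en-1-one F9. Acid closes F9 to 5,6,7-trimethoxychromen-4-one F10. Asymmetric conjugate addition of PhB(OH)2 with Pd(OCOCF3)2 and a chiral pyridine–oxazoline ligand, the ligand enantiomer chosen for the (S) product, then sets C2 by catalyst control and gives 16.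

**Step 12.** The oxyphosphonium of this very ionisable carbinol may eliminate to the flav-3-ene, and the ester may solvolyse on purification.
Fallback, setting out from 17 and returning at 19: acetolysis in AcOH buffered with NaOAc at rt goes deliberately through the flavan-4-yl cation, which acetate should capture axially to give (2S,4R)-5,6,7-trimethoxyflavan-4-yl acetate F11. LiOH in THF–H2O then gives 19.

## Further compounds

F1 | step 6 | (S)-5-hydroxy-6,7-dimethoxyflavanone | COc1cc2c(c(O)c1OC)C(=O)C[C@@H](c1ccccc1)O2
F2 | step 14 | tert-butyl (2S,4S)-4-hydroxy-6,7-dimethoxy-2-phenylchroman-5-yl carbonate | COc1cc2c(c(OC(=O)OC(C)(C)C)c1OC)[C@@H](O)C[C@@H](c1ccccc1)O2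
F3 | step 14 | chloromagnesium (2S,4R)-5,6,7-trimethoxyflavan-4-olate | COc1cc2c(c(OC)c1OC)[C@H](O[Mg]Cl)C[C@@H](c1ccccc1)O2
F4 | step 3 | (R)-3-chloro-1-phenylpropan-1-ol | O[C@H](CCCl)c1ccccc1
F5 | step 3 | (S)-[5-(3-chloro-1-phenylpropoxy)-2,3-dimethoxyphenoxy]triisopropylsilane | ClCC[C@@H](c1ccccc1)Oc1cc(O[Si](C(C)C)(C(C)C)C(C)C)c(OC)c(OC)c1
F6 | step 3 | (S)-3-[3,4-dimethoxy-5-(triisopropylsilyloxy)phenoxy]-3-phenylpropyl acetate | CC(=O)OCC[C@@H](c1ccccc1)Oc1cc(O[Si](C(C)C)(C(C)C)C(C)C)c(OC)c(OC)c1
F7 | step 3 | (S)-3-[3,4-dimethoxy-5-(triisopropylsilyloxy)phenoxy]-3-phenylpropan-1-ol | OCC[C@@H](c1ccccc1)Oc1cc(O[Si](C(C)C)(C(C)C)C(C)C)c(OC)c(OC)c1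
F8 | step 10 | 1-(2-hydroxy-4,5,6-trimethoxyphenyl)ethan-1-one | CC(=O)c1c(O)cc(OC)c(OC)c1OC
F9 | step 10 | (E)-3-(dimethylamino)-1-(2-hydroxy-4,5,6-trimethoxyphenyl)prop-2-en-1-one | CN(C)/C=C/C(=O)c1c(O)cc(OC)c(OC)c1OC
F10 | step 10 | 5,6,7-trimethoxychromen-4-one | COc1cc2occc(=O)c2c(OC)c1OC
F11 | step 12 | (2S,4R)-5,6,7-trimethoxyflavan-4-yl acetate | COc1cc2c(c(OC)c1OC)[C@H](OC(C)=O)C[C@@H](c1ccccc1)O2
A1 | alternative 1 | (S)-5,6,7-trimethoxyflavanone (identical with 16) | COc1cc2c(c(OC)c1OC)C(=O)C[C@@H](c1ccccc1)O2
A2 | alternative 1 | 3,4,5-trimethoxy-2-(trimethylsilyl)phenyl trifluoromethanesulfonate | COc1cc(OS(=O)(=O)C(F)(F)F)c([Si](C)(C)C)c(OC)c1OC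
A3 | alternative 1 | 3,4,5-trimethoxybenzyne | COC1=C(OC)C(OC)=CC#C1
A4 | alternative 1 | methyl (S)-3-hydroxy-3-phenylpropanoate | COC(=O)C[C@@H](c1ccccc1)O
A5 | alternative 2 | (S)-3-phenyl-3-(3,4,5-trimethoxyphenoxy)propanal (identical with 13) | O=CC[C@@H](c1ccccc1)Oc1cc(OC)c(OC)c(OC)c1
A6 | alternative 2 | bis[(2S,4R)-5,6,7-trimethoxyflavan-4-yl] ether | COc1cc2c(c(OC)c1OC)[C@H](O[C@@H]1C[C@@H](c3ccccc3)Oc3cc(OC)c(OC)c(OC)c31)C[C@@H](c1ccccc1)O2
A7 | alternative 3 | 5-O-allyl ether of beilschmieflavonoid B | COc1cc2c(c(OCC=C)c1OC)[C@H](O[C@@H]1C[C@@H](c3ccccc3)Oc3cc(OC)c(OC)c(OC)c31)C[C@@H](c1ccccc1)O2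
A8 | alternative 3 | 1-[(2S,4R)-5-allyloxy-6,7-dimethoxyflavan-4-yloxy]-(3S)-3-phenyl-3-(3,4,5-trimethoxyphenoxy)propyl acetate (acetal epimers) | COc1cc2c(c(OCC=C)c1OC)[C@H](OC(OC(C)=O)C[C@@H](c3ccccc3)Oc3cc(OC)c(OC)c(OC)c3)C[C@@H](c1ccccc1)O2
A9 | alternative 3 | (2S,4R)-5-allyloxy-6,7-dimethoxyflavan-4-yl (S)-3-phenyl-3-(3,4,5-trimethoxyphenoxy)propanoate | COc1cc2c(c(OCC=C)c1OC)[C@H](OC(=O)C[C@@H](c3ccccc3)Oc3cc(OC)c(OC)c(OC)c3)C[C@@H](c1ccccc1)O2
A10 | alternative 3 | (2S,4R)-5-allyloxy-6,7-dimethoxyflavan-4-ol | COc1cc2c(c(OCC=C)c1OC)[C@H](O)C[C@@H](c1ccccc1)O2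
A11 | alternative 3 | (S)-3-phenyl-3-(3,4,5-trimethoxyphenoxy)propanoic acid (identical with 14) | OC(=O)C[C@@H](c1ccccc1)Oc1cc(OC)c(OC)c(OC)c1
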